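Plan (labdane numbering: ring A = C1–C5/C10, ring B = C5–C10, ring C = O/C9/C11/C12/C13, ring D = C13/C14=C15/O/C16).
Enabling feature: ring B is cis-fused, carries oxygen at C9 next to a C8 that can be a ketone, and its C5–C6 bond lies three atoms from C8; this is the retron of an anionic oxy-Cope rearrangement of a 2-vinylbicyclo[2.2.2]oct-5-en-2-ol.
Retrosynthetic cuts, in order: O–C15 (ring D), O–C13 (ring C), C14–C15, C11–C12, C9–C11, the second C4 methyl, the C8 methyl, C6–O, then C5–C6 with C3–C8 restored (oxy-Cope), C7–C8 (vinyl addition) and the Diels–Alder bonds C1–C10 and C2–C3 (the carboxyl on C2 is excised).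
Forward: arene → masked o-benzoquinone → bicyclo[2.2.2]octenone → vinyl carbinol → ring B closed onto ring A (key step) → decoration of the decalin → ring C by epoxide opening → ring D by alkynol cycloisomerisation.
Stereochemistry: C10 (absolute) from the auxiliary-controlled Diels–Alder reaction; C5 from the rearrangement; C6, C8 and C9 from reagent approach to the convex β face of the cis-decalin; C13 from Sharpless epoxidation followed by inversion.

Key step: step 7

Remark: atom labels in the explanations are labdane labels, also for the bicyclo[2.2.2]octenes (carbinol carbon C8, ketal carbon C9, methyl-bearing bridgehead C10, other bridgehead C3, alkene C4=C5, ethano bridge C1–C2); "cis-decalin" names use these labels with 10β-methyl and 5β-H throughout; systematic names carry their own locants.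
Remark: the acrylate is made from whichever enantiomer of pantolactone favours the diene face that leads to the bridgehead configuration drawn; the two face-adducts are diastereomers and are separated.

Step 1
Reactants: 1 2,4-dimethylanisole
Product: 4 2-methoxy-3,5-dimethylphenol, via (2-methoxy-3,5-dimethylphenyl)lithium 2 (not isolated), via dimethyl (2-methoxy-3,5-dimethylphenyl)boronate 3 (not isolated)
Conditions: n-BuLi, TMEDA, Et2O, 0 °C to rt; B(OMe)3, −78 °C to rt; then AcOH, 30% H2O2, 0 °C
Reagents that add atoms: hydrogen peroxide, OO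
Why: Directed ortho-metalation by the methoxy group can only occur at the one free ortho position, and borylation followed by oxidative C–B to C–O migration should give the guaiacol whose methoxy carbon lies between the new hydroxyl and a methyl group.

Step 2
Reactants: 5 pantolactone (the enantiomer that furnishes the (1R,2S,4S) adduct in step 3); 6 acryloyl chloride
Product: 7 4,4-dimethyl-2-oxooxolan-3-yl prop-2-enoate
Conditions: Et3N, DMAP (cat.), CH2Cl2, −20 to 0 °C
Reagents that add atoms: none
Why: Acylation of the secondary hydroxyl by the acid chloride under amine base (esterification) should proceed without touching the stereocentre.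

Step 3
Reactants: 4 2-methoxy-3,5-dimethylphenol; 7 4,4-dimethyl-2-oxooxolan-3-yl prop-2-enoate
Product: 9 4,4-dimethyl-2-oxooxolan-3-yl (1R,2S,4S)-5,5-dimethoxy-4,7-dimethyl-6-oxobicyclo[2.2.2]oct-7-ene-2-carboxylate, via 6,6-dimethoxy-3,5-dimethylcyclohexa-2,4-dien-1-one 8 (not isolated)
Conditions: PhI(OAc)2, MeOH, 7 (3 equiv), slow addition of 4, 0 °C to rt; chromatography or crystallisation to one diastereomer
Reagents that add atoms: methanol, CO
Why: Oxidative dearomatisation of the guaiacol by the trivalent iodine reagent in methanol gives the masked o-benzoquinone 8, which is trapped as it forms in a Diels–Alder reaction so that its dimerisation is outrun; the acrylate CH2 should bond to the methyl-bearing diene terminus next to the ketal, the ester should sit endo under the new alkene bridge, the auxiliary decides which diene face reacts and with it the bridgehead configuration (C10), and the minor-face diastereomer is removed.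

Step 4
Reactants: 9 pantolactone ester of the bicyclic acid
Product: 10 (1R,2S,4S)-5,5-dimethoxy-4,7-dimethyl-6-oxobicyclo[2.2.2]oct-7-ene-2-carboxylic acid
Conditions: LiOH, THF/H2O, 0 °C to rt; then 1 M HCl
Reagents that add atoms: lithium hydroxide, [Li+].[OH-]
Why: Saponification of the activated ester should be fast, and the α-ketal ketone is left alone because its only α-hydrogen sits at a bridgehead and cannot enolise.

Step 5
Reactants: 10 bicyclic keto acid
Product: 12 (1R,4S)-3,3-dimethoxy-4,6-dimethylbicyclo[2.2.2]oct-5-en-2-one, via 2-thioxopyridin-1(2H)-yl ester of acid 10 11 (not isolated)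
Conditions: N-hydroxypyridine-2-thione, DCC, DMAP (cat.), CH2Cl2, rt, dark; then t-BuSH (excess), hν (tungsten lamp), 10 °C
Reagents that add atoms: none
Why: In this Barton decarboxylation the thiohydroxamate ester 11 fragments under visible light to the secondary C2 radical, which the large excess of thiol should reduce faster than it can close onto the alkene or the carbonyl group, and loss of this carbon removes the regio- and endo/exo question of step 3.

Step 6
Reactants: 12 bicyclo[2.2.2]octenone; 13 vinylmagnesium bromide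
Product: 14 (1R,2R,4S)-3,3-dimethoxy-4,6-dimethyl-2-vinylbicyclo[2.2.2]oct-5-en-2-ol
Conditions: THF, −78 to 0 °C; then aq NH4Cl
Reagents that add atoms: none
Why: Grignard 1,2-addition to the α-ketal ketone should occur from the side of the sp2 bridge, which is less crowded than the ethano bridge, so that the vinyl group ends syn to the C4=C5 alkene and C8 is set.

Step 7
Reactants: 14 vinyl carbinol
Product: 16 (4aR,8aS)-1,1-dimethoxy-5,8a-dimethyl-3,4,4a,7,8,8a-hexahydronaphthalen-2(1H)-one, via potassium C7=C8 enolate of 16 15 (not isolated)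
Conditions: KH, 18-crown-6, THF, 0 °C to rt; then aq NH4Cl
Reagents that add atoms: none
Why: KH with 18-crown-6 turns the C8 hydroxyl of 14 into a dissociated potassium alkoxide, which weakens the C3–C8 bond and lets the 1,5-diene C6=C7–C8–C3–C4=C5 undergo a [3,3]-sigmatropic shift at or near room temperature. The closest known reaction type is the anionic oxy-Cope rearrangement of 2-vinylbicyclo[2.2.2]oct-5-en-2-ols derived from masked o-benzoquinone cycloadducts, which gives cis-decalins. Ring B closes by formation of the C5–C6 σ bond through the boat-like six-membered transition state that the bicyclic cage enforces, while C3–C8 breaks and the former cyclohexene bridge becomes ring A with its alkene shifted to C3=C4. The one new stereocentre, C5, is fixed by the cage: the vinyl terminus can reach C5 only on the alkene face turned toward the carbinol bridge and the bridgehead C10 does not move, so H5 ends on the face of the C10 methyl and only the cis fusion can arise. The step needs the vinyl group syn to the C4=C5 bridge, which step 6 secures, and it needs the concerted shift to outrun fragmentation of the alkoxide, which the crown ether and the low temperature favour. Protonation of the regiodefined enolate 15 on work-up should give ketone 16 with the C9 ketal, the C8 ketone and the C4 and C10 methyl groups already in place.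

Step 8
Reactants: 16 cis-decalin ketone
Product: 19 (4aR,8aS)-1,1-dimethoxy-5,8a-dimethyl-4a,7,8,8a-tetrahydronaphthalen-2(1H)-one, via lithium C7=C8 enolate of 16 17 (not isolated), via trimethylsilyl enol ether of 16 18 (not isolated)
Conditions: LDA, TMSCl, THF, −78 °C; then Pd(OAc)2, MeCN, rt
Reagents that add atoms: none
Why: In this Saegusa–Ito oxidation deprotonation can occur only at C7 because C9 is quaternary, and divalent palladium should convert the silyl enol ether 18 into the C6=C7 enone by β-hydride elimination from the palladium enolate.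

Step 9
Reactants: 19 C6=C7 enone
Product: 21 6β-hydroxy-9,9-dimethoxy-4,10-dimethyl-cis-decal-3-en-8-one, via 6β-pinacolboryl-9,9-dimethoxy-4,10-dimethyl-cis-decal-3-en-8-one 20 (not isolated)
Conditions: CuCl (cat.), NaOtBu (cat.), Xantphos (cat.), B2pin2, MeOH, THF, rt; then 30% H2O2, aq NaHCO3, 0 °C
Reagents that add atoms: hydrogen peroxide, OO
Why: Copper-catalysed conjugate borylation followed by oxidation of the C–B bond with retention should place the oxygen on the β face of C6, because the boryl–copper species adds to the enone anti to the C4–C5 bond, that is on the convex face of the cis-decalin that carries H5.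

Step 10
Reactants: 21 6β-hydroxy ketone
Product: 22 6β-(tert-butyldimethylsilyloxy)-9,9-dimethoxy-4,10-dimethyl-cis-decal-3-en-8-one
Conditions: TBSCl, imidazole, DMF, rt
Reagents that add atoms: tert-butyldimethylsilyl chloride, CC(C)(C)[Si](C)(C)Cl
Why: Imidazole-promoted silylation of the secondary alcohol should block retro-aldol and elimination pathways of the β-hydroxy ketone in the steps that follow.

Step 11
Reactants: 22 silyl ether
Product: 23 6β-(tert-butyldimethylsilyloxy)-9,9-dimethoxy-4,10-dimethyl-3β,4β-methano-cis-decalin-8-one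
Conditions: Et2Zn, CH2I2, CH2Cl2, 0 °C to rt
Reagents that add atoms: diiodomethane, ICI
Why: Simmons–Smith cyclopropanation in the Furukawa variant should take place at the only alkene, the electron-rich trisubstituted C3=C4 bond, and although attack on the convex β face is expected either cyclopropane leads to the same gem-dimethyl group in step 13.

Step 12
Reactants: 23 cyclopropyl ketone
Product: 24 6β-(tert-butyldimethylsilyloxy)-9,9-dimethoxy-4,10-dimethyl-8-methylene-3β,4β-methano-cis-decalin
Conditions: Cp2TiMe2, toluene, 70 °C, dark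
Reagents that add atoms: dimethyltitanocene, C[Ti](C)(C1C=CC=C1)C1C=CC=C1
Why: Petasis methylenation through the thermally formed titanocene methylidene is non-basic, so the hindered α-ketal ketone should be converted into the exocyclic alkene without β-elimination of the silyloxy group.

Step 13
Reactants: 24 exocyclic alkene
Product: 25 6β-(tert-butyldimethylsilyloxy)-9,9-dimethoxy-4,4,8α,10-tetramethyl-cis-decalin
Conditions: H2 (4 atm), PtO2, AcOH, rt
Reagents that add atoms: none
Why: Heterogeneous hydrogenation should deliver hydrogen to C8 from the β face, since in the ring B chair that keeps the 6β-silyloxy group equatorial the α face of C8 is covered by the axial C1 methylene, which sets the 8α-methyl group, and under the same conditions the cyclopropane undergoes hydrogenolysis at its least substituted bond C3–CH2, the classical route from a methylcyclopropane to a gem-dimethyl group.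

Step 14
Reactants: 25 dimethyl ketal
Product: 26 6β-(tert-butyldimethylsilyloxy)-4,4,8α,10-tetramethyl-cis-decalin-9-one
Conditions: PPTS, acetone/H2O, 45 °C
Reagents that add atoms: water, O
Why: Acid-catalysed ketal hydrolysis is driven by relief of strain at the crowded C9, and the weak pyridinium acid should leave the silyl ether intact and keep enolisation toward C8, which would endanger the 8α-methyl centre, slow.

Step 15
Reactants: 26 C9 ketone
Product: 27 6β-(tert-butyldimethylsilyloxy)-9α,11-epoxy-11-methylene-extended spiro-oxirane of 4,4,8α,10-tetramethyl-cis-decalin (oxirane oxygen α and CH2 β at C9)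
Conditions: Me3S+ I−, n-BuLi, THF, −10 °C; then 26, −10 °C to rt
Reagents that add atoms: trimethylsulfonium iodide, C[S+](C)C.[I-]
Why: In this Corey–Chaykovsky epoxidation the small sulfonium ylide adds irreversibly to the hindered ketone along the β trajectory, which meets only H5 and H7 while the α face is closed by C1 and the 8α-methyl group, so C11 ends β and the oxygen α at C9.

Step 16
Reactants: 27 spiro-epoxide; 28 2-methylprop-2-en-1-ol
Product: 30 6β-(tert-butyldimethylsilyloxy)-9α-hydroxy-9β-[3-(hydroxymethyl)but-3-en-1-yl]-4,4,8α,10-tetramethyl-cis-decalin, via dilithium 2-methylideneprop-1-yl-3-olate dianion of 28 29 (not isolated)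
Conditions: 28, n-BuLi (2.2 equiv), TMEDA, Et2O, 0 °C to rt; then CuI (cat.), 27, THF, −40 °C to rt; aq NH4Cl
Reagents that add atoms: none
Why: SN2 opening of the 2,2-disubstituted epoxide at its CH2 carbon by the allylic carbanion of the methallyl alcohol dianion (copper-assisted allyl-metal epoxide opening) should form the C11–C12 bond and deliver the 2-substituted allylic alcohol without protecting groups.

Step 17
Reactants: 30 allylic alcohol
Product: 31 6β-(tert-butyldimethylsilyloxy)-9α-hydroxy-9β-{2-[(2S)-2-(hydroxymethyl)oxiran-2-yl]ethyl}-4,4,8α,10-tetramethyl-cis-decalin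
Conditions: Ti(OiPr)4 (cat.), L-(+)-diethyl tartrate (cat.), t-BuOOH, 4 Å MS, CH2Cl2, −20 °C
Reagents that add atoms: tert-butyl hydroperoxide, CC(C)(C)OO
Why: Sharpless asymmetric epoxidation of the 2-substituted allylic alcohol is reagent-controlled, and L-(+)-tartrate should give the (S)-epoxy alcohol (as it does with 2-methylprop-2-en-1-ol) irrespective of the remote decalin, the catalytic low-temperature conditions keeping the tertiary C9 hydroxyl from opening the epoxide early.

Step 18
Reactants: 31 epoxy alcohol
Product: 32 6β-(tert-butyldimethylsilyloxy)-9α-hydroxy-9β-{2-[(2R)-2-formyloxiran-2-yl]ethyl}-4,4,8α,10-tetramethyl-cis-decalin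
Conditions: Dess–Martin periodinane, NaHCO3, CH2Cl2, 0 °C to rt
Reagents that add atoms: none
Why: Dess–Martin oxidation of the primary alcohol under bicarbonate buffer should give the epoxy aldehyde, which has no α-hydrogen to lose, while the tertiary alcohol cannot be oxidised.

Step 19
Reactants: 32 epoxy aldehyde
Product: 33 6β-(tert-butyldimethylsilyloxy)-9α-hydroxy-9β-{2-[(2S)-2-ethynyloxiran-2-yl]ethyl}-4,4,8α,10-tetramethyl-cis-decalin
Conditions: dimethyl (1-diazo-2-oxopropyl)phosphonate, K2CO3, MeOH, 0 °C to rt
Reagents that add atoms: dimethyl (1-diazo-2-oxopropyl)phosphonate, CC(=O)C(=[N+]=[N-])P(=O)(OC)OC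
Why: Seyferth–Gilbert homologation in the Ohira–Bestmann variant should convert the non-enolisable aldehyde into the terminal alkyne C14≡C15 under mild carbonate conditions that leave the epoxide and the silyl ether untouched.

Step 20
Reactants: 33 ethynyl epoxide
Product: 34 6β,9α-dihydroxy-9β-{2-[(2S)-2-ethynyloxiran-2-yl]ethyl}-4,4,8α,10-tetramethyl-cis-decalin
Conditions: TBAF, THF, rt
Reagents that add atoms: none
Why: Fluoride-induced cleavage of the Si–O bond should free the C6 hydroxyl under conditions that the epoxide and the alkyne tolerate.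

Step 21
Reactants: 34 diol
Product: 35 6β-acetoxy-9α-hydroxy-9β-{2-[(2S)-2-ethynyloxiran-2-yl]ethyl}-4,4,8α,10-tetramethyl-cis-decalin
Conditions: Ac2O, DMAP (cat.), pyridine, CH2Cl2, rt
Reagents that add atoms: acetic anhydride, CC(=O)OC(C)=O
Why: DMAP-catalysed acetylation should be selective for the secondary C6 alcohol because the tertiary C9 hydroxyl is too hindered to acylate, so the acetate is in place before the acid-sensitive ring D exists.

Step 22
Reactants: 35 acetoxy epoxide
Product: 36 (13R)-6β-acetoxy-9α,13-epoxy-5β-labd-14-yn-16-ol (8α-methyl)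
Conditions: CSA (cat.), CH2Cl2, −20 to 0 °C
Reagents that add atoms: none
Why: Acid-catalysed 5-exo-tet opening of the epoxide by the C9 hydroxyl at the tertiary propargylic carbon closes ring C with inversion at C13, turning the (S)-epoxide into the (13R) ether and freeing the C16 hydroxyl, and the electron-withdrawing ethynyl group should keep the substitution on the SN2 side so that the configuration is transferred faithfully.

Step 23
Reactants: 36 alkynol
Product: 37 (13R)-6β-acetoxy-9α,13:15,16-diepoxy-5β-labd-14-ene (8α-methyl; CNP0242014.2)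
Conditions: Mo(CO)6 (cat.), Et3N, Et2O, hν (350 nm), rt
Reagents that add atoms: none
Why: Molybdenum-catalysed endo cycloisomerisation of the but-3-yn-1-ol unit through a metal vinylidene (alkynol cycloisomerisation) should close ring D as the 2,3-dihydrofuran under basic conditions, so the acid-labile spiro enol ether is formed last and is purified on base-washed silica.

Compound list
1 | 2,4-dimethylanisole | COc1ccc(C)cc1C | starting material
2 | (2-methoxy-3,5-dimethylphenyl)lithium | COc1c(C)cc(C)cc1[Li] | intermediate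
3 | dimethyl (2-methoxy-3,5-dimethylphenyl)boronate | COB(OC)c1cc(C)cc(C)c1OC | intermediate
4 | 2-methoxy-3,5-dimethylphenol | COc1c(C)cc(C)cc1O | intermediate
5 | pantolactone (one enantiomer, drawn without its configuration here and in 7 and 9) | CC1(C)COC(=O)C1O | starting material
6 | acryloyl chloride | C=CC(=O)Cl | starting material
7 | 4,4-dimethyl-2-oxooxolan-3-yl prop-2-enoate | C=CC(=O)OC1C(=O)OCC1(C)C | intermediate
8 | 6,6-dimethoxy-3,5-dimethylcyclohexa-2,4-dien-1-one | COC1(OC)C(=O)C=C(C)C=C1C | intermediate
9 | 4,4-dimethyl-2-oxooxolan-3-yl (1R,2S,4S)-5,5-dimethoxy-4,7-dimethyl-6-oxobicyclo[2.2.2]oct-7-ene-2-carboxylate | O=C1C(OC)(OC)[C@@]2(C)C[C@H](C(=O)OC3C(=O)OCC3(C)C)[C@@H]1C(C)=C2 | intermediate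
10 | (1R,2S,4S)-5,5-dimethoxy-4,7-dimethyl-6-oxobicyclo[2.2.2]oct-7-ene-2-carboxylic acid | O=C1C(OC)(OC)[C@@]2(C)C[C@H](C(=O)O)[C@@H]1C(C)=C2 | intermediate
11 | 2-thioxopyridin-1(2H)-yl ester of acid 10 | O=C1C(OC)(OC)[C@@]2(C)C[C@H](C(=O)On3ccccc3=S)[C@@H]1C(C)=C2 | intermediate
12 | (1R,4S)-3,3-dimethoxy-4,6-dimethylbicyclo[2.2.2]oct-5-en-2-one | O=C1C(OC)(OC)[C@@]2(C)CC[C@@H]1C(C)=C2 | intermediate
13 | vinylmagnesium bromide | C=C[Mg]Br | starting material
14 | (1R,2R,4S)-3,3-dimethoxy-4,6-dimethyl-2-vinylbicyclo[2.2.2]oct-5-en-2-ol | C=C[C@]1(O)C(OC)(OC)[C@@]2(C)CC[C@@H]1C(C)=C2 | intermediate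
15 | potassium C7=C8 enolate of 16 | C1C=C([O-])C(OC)(OC)[C@@]2(C)CCC=C(C)[C@@H]12.[K+] | intermediate
16 | (4aR,8aS)-1,1-dimethoxy-5,8a-dimethyl-3,4,4a,7,8,8a-hexahydronaphthalen-2(1H)-one | C1CC(=O)C(OC)(OC)[C@@]2(C)CCC=C(C)[C@@H]12 | intermediate
17 | lithium C7=C8 enolate of 16 | C1C=C([O-])C(OC)(OC)[C@@]2(C)CCC=C(C)[C@@H]12.[Li+] | intermediate
18 | trimethylsilyl enol ether of 16 | C1C=C(O[Si](C)(C)C)C(OC)(OC)[C@@]2(C)CCC=C(C)[C@@H]12 | intermediate
19 | (4aR,8aS)-1,1-dimethoxy-5,8a-dimethyl-4a,7,8,8a-tetrahydronaphthalen-2(1H)-one | C1=CC(=O)C(OC)(OC)[C@@]2(C)CCC=C(C)[C@@H]12 | intermediate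
20 | 6β-pinacolboryl-9,9-dimethoxy-4,10-dimethyl-cis-decal-3-en-8-one | CC1(C)OB(OC1(C)C)[C@@H]2CC(=O)C(OC)(OC)[C@@]3(C)CCC=C(C)[C@@H]23 | intermediate
21 | 6β-hydroxy-9,9-dimethoxy-4,10-dimethyl-cis-decal-3-en-8-one | O[C@@H]1CC(=O)C(OC)(OC)[C@@]2(C)CCC=C(C)[C@@H]12 | intermediate
22 | 6β-(tert-butyldimethylsilyloxy)-9,9-dimethoxy-4,10-dimethyl-cis-decal-3-en-8-one | CC(C)(C)[Si](C)(C)O[C@@H]1CC(=O)C(OC)(OC)[C@@]2(C)CCC=C(C)[C@@H]12 | intermediate
23 | 6β-(tert-butyldimethylsilyloxy)-9,9-dimethoxy-4,10-dimethyl-3β,4β-methano-cis-decalin-8-one | CC(C)(C)[Si](C)(C)O[C@@H]1CC(=O)C(OC)(OC)[C@@]2(C)CC[C@@H]3C[C@]3(C)[C@@H]12 | intermediate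
24 | 6β-(tert-butyldimethylsilyloxy)-9,9-dimethoxy-4,10-dimethyl-8-methylene-3β,4β-methano-cis-decalin | CC(C)(C)[Si](C)(C)O[C@@H]1CC(=C)C(OC)(OC)[C@@]2(C)CC[C@@H]3C[C@]3(C)[C@@H]12 | intermediate
25 | 6β-(tert-butyldimethylsilyloxy)-9,9-dimethoxy-4,4,8α,10-tetramethyl-cis-decalin | CC(C)(C)[Si](C)(C)O[C@@H]1C[C@@H](C)C(OC)(OC)[C@@]2(C)CCCC(C)(C)[C@@H]12 | intermediate
26 | 6β-(tert-butyldimethylsilyloxy)-4,4,8α,10-tetramethyl-cis-decalin-9-one | CC(C)(C)[Si](C)(C)O[C@@H]1C[C@@H](C)C(=O)[C@@]2(C)CCCC(C)(C)[C@@H]12 | intermediate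
27 | spiro-oxirane at C9 of 26 (oxirane oxygen α, oxirane CH2 = C11 β) | CC(C)(C)[Si](C)(C)O[C@@H]1C[C@@H](C)[C@]3(CO3)[C@@]2(C)CCCC(C)(C)[C@@H]12 | intermediate
28 | 2-methylprop-2-en-1-ol | C=C(C)CO | starting material
29 | dilithium dianion of 28 (allylic carbanion and alkoxide) | [Li+].[Li+].[CH2-]C(=C)C[O-] | intermediate
30 | 6β-(tert-butyldimethylsilyloxy)-9α-hydroxy-9β-[3-(hydroxymethyl)but-3-en-1-yl]-4,4,8α,10-tetramethyl-cis-decalin | CC(C)(C)[Si](C)(C)O[C@@H]1C[C@@H](C)[C@](O)(CCC(=C)CO)[C@@]2(C)CCCC(C)(C)[C@@H]12 | intermediate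
31 | 6β-(tert-butyldimethylsilyloxy)-9α-hydroxy-9β-{2-[(2S)-2-(hydroxymethyl)oxiran-2-yl]ethyl}-4,4,8α,10-tetramethyl-cis-decalin | CC(C)(C)[Si](C)(C)O[C@@H]1C[C@@H](C)[C@](O)(CC[C@]3(CO)CO3)[C@@]2(C)CCCC(C)(C)[C@@H]12 | intermediate
32 | 6β-(tert-butyldimethylsilyloxy)-9α-hydroxy-9β-{2-[(2R)-2-formyloxiran-2-yl]ethyl}-4,4,8α,10-tetramethyl-cis-decalin | CC(C)(C)[Si](C)(C)O[C@@H]1C[C@@H](C)[C@](O)(CC[C@]3(C=O)CO3)[C@@]2(C)CCCC(C)(C)[C@@H]12 | intermediate
33 | 6β-(tert-butyldimethylsilyloxy)-9α-hydroxy-9β-{2-[(2S)-2-ethynyloxiran-2-yl]ethyl}-4,4,8α,10-tetramethyl-cis-decalin | CC(C)(C)[Si](C)(C)O[C@@H]1C[C@@H](C)[C@](O)(CC[C@]3(C#C)CO3)[C@@]2(C)CCCC(C)(C)[C@@H]12 | intermediate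
34 | 6β,9α-dihydroxy-9β-{2-[(2S)-2-ethynyloxiran-2-yl]ethyl}-4,4,8α,10-tetramethyl-cis-decalin | O[C@@H]1C[C@@H](C)[C@](O)(CC[C@]3(C#C)CO3)[C@@]2(C)CCCC(C)(C)[C@@H]12 | intermediate
35 | 6β-acetoxy-9α-hydroxy-9β-{2-[(2S)-2-ethynyloxiran-2-yl]ethyl}-4,4,8α,10-tetramethyl-cis-decalin | CC(=O)O[C@@H]1C[C@@H](C)[C@](O)(CC[C@]3(C#C)CO3)[C@@]2(C)CCCC(C)(C)[C@@H]12 | intermediate
36 | (13R)-6β-acetoxy-9α,13-epoxy-5β-labd-14-yn-16-ol (8α-methyl) | CC(=O)O[C@@H]1C[C@@H](C)[C@]2(CC[C@@](C#C)(CO)O2)[C@@]2(C)CCCC(C)(C)[C@@H]12 | intermediate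
37 | (13R)-6β-acetoxy-9α,13:15,16-diepoxy-5β-labd-14-ene (8α-methyl) | CC(=O)O[C@@H]1C[C@@H](C)[C@]2(CC[C@]3(C=COC3)O2)[C@@]2(C)CCCC(C)(C)[C@@H]12 | target

Total step count: 23. Longest linear sequence: 22 steps (steps 1 and 3–23, from 2,4-dimethylanisole); step 2 is the one-step side branch.

Steps most likely to fail

1. Step 3. The purely thermal cycloaddition may discriminate poorly between the two faces of the diene, so that the diastereomers form in similar amounts and their separation costs most of the material. Fallback, from 4 and back at 10: the same oxidation of 4 in methanol in the presence of methyl acrylate should give the racemic methyl ester F1; LiOH hydrolysis gives the racemic acid F2; classical resolution by crystallisation with 1-phenylethylamine (whichever enantiomer gives the less soluble salt of the required acid) gives the 1-phenylethylammonium salt F3, and acidification releases 10.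

2. Step 13. Hydrogen may be delivered to the α face of the exocyclic alkene, or the alkene may migrate into the ring before it is reduced, so that the 8β-methyl epimer is formed. Fallback, from 24 and back at 25: TBAF should free the hydroxyl to give the homoallylic alcohol F4; hydroxyl-directed homogeneous hydrogenation with [Ir(cod)(PCy3)(py)]PF6 and H2 in CH2Cl2 delivers hydrogen to C8 from the face of the 6β-hydroxyl and should give the 8α-methyl alcohol F5 with the cyclopropane intact; TBSCl and imidazole restore the silyl ether F6, and PtO2/H2/AcOH then only has to open the cyclopropane to reach 25.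

3. Step 16. The strongly basic dianion may isomerise the epoxide to an allylic alcohol by β-elimination, or substitution at the neopentyl-type CH2 may be too slow. Fallback, from 27 and back at 30: LiI and AcOH in THF should open the epoxide to the iodohydrin F7; Keck radical allylation with tributyl[2-({[tert-butyl(dimethyl)silyl]oxy}methyl)prop-2-en-1-yl]stannane and AIBN in benzene at 80 °C forms the C11–C12 bond through a primary radical that is indifferent to the neighbouring quaternary centre and should give the bis-silyl ether F8; PPTS in methanol removes the primary allylic silyl group selectively to give 30.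

Further compounds
F1 | step 3 | racemic methyl 5,5-dimethoxy-4,7-dimethyl-6-oxobicyclo[2.2.2]oct-7-ene-2-carboxylate (ester syn to the alkene bridge) | O=C1C(OC)(OC)[C@@]2(C)C[C@H](C(=O)OC)[C@@H]1C(C)=C2.O=C1C(OC)(OC)[C@]2(C)C[C@@H](C(=O)OC)[C@H]1C(C)=C2
F2 | step 3 | racemic 5,5-dimethoxy-4,7-dimethyl-6-oxobicyclo[2.2.2]oct-7-ene-2-carboxylic acid | O=C1C(OC)(OC)[C@@]2(C)C[C@H](C(=O)O)[C@@H]1C(C)=C2.O=C1C(OC)(OC)[C@]2(C)C[C@@H](C(=O)O)[C@H]1C(C)=C2
F3 | step 3 | 1-phenylethylammonium salt of acid 10 (amine drawn without its configuration) | O=C1C(OC)(OC)[C@@]2(C)C[C@H](C(=O)[O-])[C@@H]1C(C)=C2.CC([NH3+])c1ccccc1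
F4 | step 13 | 6β-hydroxy-9,9-dimethoxy-4,10-dimethyl-8-methylene-3β,4β-methano-cis-decalin | O[C@@H]1CC(=C)C(OC)(OC)[C@@]2(C)CC[C@@H]3C[C@]3(C)[C@@H]12
F5 | step 13 | 6β-hydroxy-9,9-dimethoxy-4,8α,10-trimethyl-3β,4β-methano-cis-decalin | O[C@@H]1C[C@@H](C)C(OC)(OC)[C@@]2(C)CC[C@@H]3C[C@]3(C)[C@@H]12
F6 | step 13 | 6β-(tert-butyldimethylsilyloxy)-9,9-dimethoxy-4,8α,10-trimethyl-3β,4β-methano-cis-decalin | CC(C)(C)[Si](C)(C)O[C@@H]1C[C@@H](C)C(OC)(OC)[C@@]2(C)CC[C@@H]3C[C@]3(C)[C@@H]12
F7 | step 16 | 6β-(tert-butyldimethylsilyloxy)-9α-hydroxy-9β-(iodomethyl)-4,4,8α,10-tetramethyl-cis-decalin | CC(C)(C)[Si](C)(C)O[C@@H]1C[C@@H](C)[C@](O)(CI)[C@@]2(C)CCCC(C)(C)[C@@H]12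
F8 | step 16 | 6β-(tert-butyldimethylsilyloxy)-9α-hydroxy-9β-{3-[(tert-butyldimethylsilyloxy)methyl]but-3-en-1-yl}-4,4,8α,10-tetramethyl-cis-decalin | CC(C)(C)[Si](C)(C)O[C@@H]1C[C@@H](C)[C@](O)(CCC(=C)CO[Si](C)(C)C(C)(C)C)[C@@]2(C)CCCC(C)(C)[C@@H]12
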